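Structural features

The target is a linear B-type tetramer of four flavan-3-ol units: unit T (top, epicatechin), unit M (epiafzelechin, the only unit whose ring B is 4-hydroxyphenyl), unit U (epicatechin) and unit B (bottom, epicatechin). Three C(sp3)–C(sp2) interflavan bonds join them: C4(T)–C6(M), C4(M)–C8(U) and C4(U)–C6(B). Every unit is (2R,3R) with the C2 aryl group and the C3 hydroxyl cis, and in units T, M and U the C4 substituent is trans to O3 (4β); this gives eleven stereocentres, contiguous as C2–C3–C4 in three units and C2–C3 in unit B. The fifteen free phenols are sensitive to air and base, and the interflavan bonds and the benzylic C2–O1 ethers are acid-labile. The real difficulty is regiochemical: two of the three bonds end at C6, the ring A carbon between O5 and O7 and para to O1, whereas an intact 5,7-dioxygenated chroman reacts preferentially at C8. In addition, unit M is not a cheap pool compound and has to serve both as nucleophile (C6) and as electrophile (C4). The key step exploits the fact that in rings A of units M and B the interflavan carbon C6 is para to the pyran oxygen O1. As long as ring C is absent, ring A is a phloroglucinol ring whose three CH carbons are equivalent, and an ether oxygen para to the flavanyl group has two equivalent ortho carbons. If ring C is built (O1–C2, then C4–C4a) after the interflavan bond exists, the bond can only become 4→6.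

Logic of the disconnections

In one sentence: ring C of unit M (and, in the same way, of unit B) is closed by a 6-endo Friedel–Crafts epoxy-arene cyclization of 10 (and 20), an epoxy ether of a flavanyl-phloroglucinol in which the flavanyl group is para to the ether oxygen.

22 ⇒ 21. The sixteen O–CH2Ph bonds are cut. Hydrogenolysis is the only deprotection compatible with acid-labile interflavan bonds and oxidation-prone phenols. The gain is that all earlier intermediates are ethers that tolerate Lewis acids, DDQ and base. The demand is that the three hydroxyls of unit B set free by the last ring closure need no further protection.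

21 ⇒ 20. The C4–C4a bond of unit B is cut, opening ring C of unit B to an aryl ether with a terminal epoxide. Because the ether oxygen is para to the flavanyl group, both ortho carbons give the 4→6 isomer. The gain is that C2 and C3 of unit B move into a small epoxy alcohol. The demand is a 6-endo Friedel–Crafts closure in the presence of three interflavan bonds.

20 ⇒ 16 + 19. The O1–C2 bond of unit B is cut. This separates the whole trimer from a two-stereocentre fragment. The forward step must invert the carbinol carbon cleanly and must etherify the one phenolic oxygen of 16 that is para to the flavanyl group.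

16 ⇒ 15 ⇒ 13 + 14. The C4(M)–C8(U) bond is cut (after the three acetates are put back). C8 is the intrinsically preferred nucleophilic carbon of a 5,7-dibenzyloxyflavan, so this is the one interflavan bond that a classical cationic coupling forms without help, and cutting here gives two halves of similar size. The acetates in 14 silence the phloroglucinol ring, which would otherwise be the most nucleophilic site. The forward step must attack anti to the 3-benzyloxy group of unit M (4β) and at C8 rather than C6 of unit U.

13 ⇒ 12 ⇒ 11. The C4–O bond of the activating ether on unit M is cut, then three O–benzyl bonds. C4 of unit M can be made electrophilic only after its ring C exists. The demand is hydride abstraction at the only CH2 C4 of 12, with every hydroxyl capped.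

11 ⇒ 10 (key disconnection). The C4–C4a bond of unit M is cut. Ring C of the non-pool unit M disappears, and with it the C6/C8 question, because the arene of 10 has two equivalent carbons ortho to the ether oxygen. The gain is that the epiafzelechin unit is replaced by an epoxy alcohol with two stereocentres and a flavanyl-phloroglucinol. The demand is closure at the terminal epoxide carbon without ionization of the benzylic C2–O1 ether.

10 ⇒ 6 + 9. The O1–C2 bond of unit M is cut. The forward etherification must take the hydroxyl of 6 that is para to the flavanyl group and must invert the carbinol carbon of 9, so that the erythro epoxy alcohol becomes the 2,3-cis flavan.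

6 (and through it 14) ⇒ 4 + 5. The C4(T)–aryl bond is cut. With C3-symmetric 5 all three ring carbons are equivalent, so no regiochemistry arises in this coupling. Compound 6 is used twice: as the precursor of the T–M half, and as 14, which brings unit U together with ring A of unit B. The demand is mono-alkylation (excess 5) and attack anti to the 3-benzyloxy group.

4 ⇒ 3 ⇒ 2 ⇒ 1. The C4–O bond is cut, then the O–benzyl bonds. Compound 1 supplies C2 and C3 of units T and U from the chiral pool; the demand is selective hydride abstraction at C4.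

9 ⇒ 8 ⇒ 7, and 19 ⇒ 18 ⇒ 17. The epoxide oxygen is removed, then the bond between the carbinol carbon and the vinyl group is cut. The demand is an epoxidation that is both enantioselective and erythro-selective, met by a kinetic resolution.

Other disconnections considered

Alternative 1: The three C4–aryl bonds are cut and all are formed by Lewis-acid Friedel–Crafts coupling of 4-alkoxyflavans with intact flavan nucleophiles. For the two 4→6 bonds, C8 of the nucleophile is capped with bromine, as in A1 (unit B) and A2 (unit M), and the bromine is removed in the final hydrogenolysis. This is the route that comes to mind first. The chosen plan is preferred for three reasons. A2 needs a separate de novo synthesis of an epiafzelechin before any coupling, followed by bromination and a C4 oxidation next to an aryl bromide. Both 4→6 couplings would have to take place at the hindered carbon of a ring deactivated by bromine, where self-condensation of the electrophile is expected to compete. And the chosen plan creates unit M in the same two operations that define the 4→6 bond, with the most nucleophilic possible arene (5) receiving the upper unit.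

Alternative 2: The same bonds are cut as carbonyl additions. A4, after bromine–lithium exchange, would add to the ketone A3, and the tertiary benzylic hydroxyl would then be removed by ionic hydrogenation. Regiochemistry is fixed by the position of the metal. The chosen plan is preferred on mechanistic grounds. An external hydride should approach the C4 cation anti to the axial 3-silyloxy group, which places the aryl group cis to O3 (4α), the opposite of all three linkages of the target. A4 can only be made if C8 is blocked during bromination, so the blocking problem returns. A3 is an enolizable ketone whose enolate can open ring C by β-elimination of the phenoxide.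

Alternative 3: The O1–C2 bonds of units M and B are cut instead of C4–C4a. The upper unit 4 would be coupled to the symmetric trihydroxyphenyl ring of an open-chain unit A5, and ring C would then be closed by invertive Mitsunobu displacement at the benzylic carbinol. The chosen plan is preferred because the p-benzyloxybenzylic carbinol of A5 should ionize under the Lewis acid needed for the coupling and close prematurely by an SN1 path to the 2,3-trans flavan. After the coupling, two different ortho phenols (next to and remote from the new flavanyl group) could close the ring, so the 6/8 question is only postponed. Forming O1–C2 first, on the least hindered hydroxyl, and closing at carbon removes both problems.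

Key step: step 8

Remark: units are lettered T, M, U, B from the top; flavan numbering is used within each unit; "4β" means that the C4 substituent is trans to O3; the phloroglucinol ring of 6, 10, 14–16 and 20 is numbered as benzene-1,3,5-triol with the flavanyl group on C2. Compounds 1, 5, 7 and 17 are taken as commercial. The 2-ethoxyethoxy group of 4 and 13 is drawn 4β; it is lost in the next coupling, so its configuration has no consequence.

Step 1
Reactants: 1 (−)-epicatechin
Product: 2 5,7,3′,4′-tetra-O-benzyl-(−)-epicatechin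
Conditions: BnBr (4.4 equiv), K2CO3, DMF, 0 °C to rt
Reagents that add atoms: benzyl bromide, BrCc1ccccc1
Why: Williamson etherification; K2CO3 deprotonates only the four phenols, so the secondary 3-OH stays free and C2 and C3 are untouched.

Step 2
Reactants: 2 5,7,3′,4′-tetra-O-benzyl-(−)-epicatechin
Product: 3 3,5,7,3′,4′-penta-O-benzyl-(−)-epicatechin
Conditions: NaH, BnBr, Bu4NI (cat.), DMF, 0 °C to rt
Reagents that add atoms: benzyl bromide, BrCc1ccccc1
Why: Williamson etherification of the sodium alkoxide; with all phenols already capped there is no quinone-methide pathway for epimerization at C2.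

Step 3
Reactants: 3 3,5,7,3′,4′-penta-O-benzyl-(−)-epicatechin
Product: 4 3,5,7,3′,4′-penta-O-benzyl-4β-(2-ethoxyethoxy)-(−)-epicatechin
Conditions: DDQ (2 equiv), 2-ethoxyethanol (5 equiv), CH2Cl2, rt
Reagents that add atoms: 2-ethoxyethanol, CCOCCO
Why: DDQ abstracts hydride from C4, which is benzylic to the electron-rich ring A, and the alcohol traps the cation anti to the 3-benzyloxy group (4β); this is the standard oxidative C4 activation of benzylated flavan-3-ols.

Step 4
Reactants: 4 3,5,7,3′,4′-penta-O-benzyl-4β-(2-ethoxyethoxy)-(−)-epicatechin; 5 phloroglucinol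
Product: 6 3,5,7,3′,4′-penta-O-benzyl-epicatechin-(4β→2)-phloroglucinol
Conditions: 5 (5 equiv), BF3·OEt2 (0.5 equiv), THF–CH2Cl2, −40 to 0 °C
Reagents that add atoms: none
Why: Friedel–Crafts alkylation by the C4 cation; 5 is C3-symmetric, so a single constitution results, and the excess suppresses double alkylation. Attack anti to the 3-benzyloxy group sets C4 of unit T (and, through 14, of unit U) as 4β.

Step 5
Reactants: 7 4-(benzyloxy)benzaldehyde
Product: 8 rac-1-[4-(benzyloxy)phenyl]prop-2-en-1-ol
Conditions: CH2=CHMgBr, THF, 0 °C; aq NH4Cl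
Reagents that add atoms: vinylmagnesium bromide, C=C[Mg]Br
Why: Grignard 1,2-addition to the aldehyde; the racemate is wanted as substrate for the resolution.

Step 6
Reactants: 8 rac-1-[4-(benzyloxy)phenyl]prop-2-en-1-ol
Product: 9 (S)-[4-(benzyloxy)phenyl][(2R)-oxiran-2-yl]methanol
Conditions: Ti(OiPr)4 (15 mol %), L-(+)-diisopropyl tartrate (18 mol %), t-BuOOH (0.6 equiv), 4 Å molecular sieves, CH2Cl2, −20 °C
Reagents that add atoms: tert-butyl hydroperoxide, CC(C)(C)OO
Why: Sharpless kinetic resolution; with the L-(+)-tartrate the (R)-enantiomer of 8 should be epoxidized fast and erythro-selectively, while the (S)-enantiomer stays behind and is separated. The oxirane carbon (R) becomes C3 of unit M, and the carbinol carbon (S) is the one inverted in step 7.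

Step 7
Reactants: 6 3,5,7,3′,4′-penta-O-benzyl-epicatechin-(4β→2)-phloroglucinol; 9 (S)-[4-(benzyloxy)phenyl][(2R)-oxiran-2-yl]methanol
Product: 10 5-O-{(R)-[4-(benzyloxy)phenyl][(2R)-oxiran-2-yl]methyl} ether of 6
Conditions: PPh3, DIAD, toluene–THF, 0 °C; 6 in slight excess
Reagents that add atoms: none
Why: Mitsunobu etherification with SN2 inversion at the carbinol carbon (S to R), which sets C2 of unit M; the neighbouring epoxide disfavours ionization. The hydroxyl para to the flavanyl group should react because the other two are flanked by the flavan-4-yl group with its 3- and 5-benzyloxy substituents.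

Step 8
Reactants: 10 5-O-{(R)-[4-(benzyloxy)phenyl][(2R)-oxiran-2-yl]methyl} ether of 6
Product: 11 3,5,7,3′,4′-penta-O-benzyl-epicatechin-(4β→6)-4′-O-benzyl-(−)-epiafzelechin
Conditions: BF3·OEt2 (20 mol %), CH2Cl2, −78 to −30 °C
Reagents that add atoms: none
Why: The Lewis acid activates the epoxide oxygen, and the carbon ortho to the ether oxygen of the phloroglucinol-type ring (activated by O1 and the two free hydroxyls) attacks the terminal epoxide carbon in an SN2-like Friedel–Crafts alkylation; loss of the ring proton restores the arene and leaves O3 as the free hydroxyl. The closest known reaction type is the Lewis-acid-promoted epoxy-arene cyclization of aryl glycidyl ethers to chroman-3-ols. Ring C of unit M is closed in the 6-endo-tet mode at the epoxide (new bond C4–C4a). No stereocentre is created: C2 of unit M was fixed by the Mitsunobu inversion of step 7 and C3 by the epoxidation of step 6, and no bond at either carbon is touched, so the 2,3-cis (2R,3R) relationship of 10 is carried into the ring. The step needs three selectivities. Which aromatic carbon closes does not matter, because the two carbons ortho to the ether oxygen are exchanged by rotation about the aryl–C4(T) axis; the flavanyl group is para to that oxygen and must therefore end at C6, which writes the 4→6 bond without a blocking group. Closure at the terminal carbon (6-endo) rather than at C3 (5-exo, to a dihydrobenzofuran) is secured by the primary terminus, by the inductive effect of the C2–O bonds on C3 and by the strain of the shorter tether. Ionization of the benzylic C2–O1 ether is held back by the catalytic amount of Lewis acid, the low temperature and the high nucleophilicity of the ring, which makes the intramolecular alkylation fast.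

Step 9
Reactants: 11 3,5,7,3′,4′-penta-O-benzyl-epicatechin-(4β→6)-4′-O-benzyl-(−)-epiafzelechin
Product: 12 3,5,7,3′,4′-penta-O-benzyl-epicatechin-(4β→6)-3,5,7,4′-tetra-O-benzyl-epiafzelechin
Conditions: NaH (4 equiv), BnBr (3.6 equiv), Bu4NI (cat.), DMF, 0 °C to rt
Reagents that add atoms: benzyl bromide, BrCc1ccccc1
Why: Williamson etherification of the two phenols and the 3-OH of unit M; no free phenol remains para to a benzylic carbon, so no stereocentre is at risk.

Step 10
Reactants: 12 3,5,7,3′,4′-penta-O-benzyl-epicatechin-(4β→6)-3,5,7,4′-tetra-O-benzyl-epiafzelechin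
Product: 13 derivative of 12 with a 4β-(2-ethoxyethoxy) group on C4 of unit M
Conditions: DDQ (2 equiv), 2-ethoxyethanol (5 equiv), CH2Cl2, rt
Reagents that add atoms: 2-ethoxyethanol, CCOCCO
Why: The same oxidative C4 activation as in step 3, now at the only CH2 C4 of the dimer. The tertiary C4–H of unit T is flanked by two aryl rings and lies near the plane of ring A, poorly aligned for hydride abstraction.

Step 11
Reactants: 6 3,5,7,3′,4′-penta-O-benzyl-epicatechin-(4β→2)-phloroglucinol
Product: 14 tri-O-acetate of 6
Conditions: Ac2O, pyridine, DMAP (cat.), CH2Cl2, rt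
Reagents that add atoms: acetic anhydride, CC(=O)OC(C)=O
Why: Acetylation of the three phenols; the triacetoxyphenyl ring is deactivated, so C8 of the flavan becomes the most nucleophilic carbon of 14.

Step 12
Reactants: 13 derivative of 12 with a 4β-(2-ethoxyethoxy) group on C4 of unit M; 14 tri-O-acetate of 6
Product: 15 [penta-O-benzyl-epicatechin]-(4β→6)-[3,5,7,4′-tetra-O-benzyl-epiafzelechin]-(4β→8)-[penta-O-benzyl-epicatechin]-(4β→2)-phloroglucinol triacetate
Conditions: Me3SiOTf (0.1 equiv), 14 (2.5 equiv), CH2Cl2, −78 °C; 13 added slowly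
Reagents that add atoms: none
Why: Lewis-acid Friedel–Crafts coupling of the C4 cation of unit M with C8 of unit U, the intrinsically preferred position of a 5,7-dibenzyloxyflavan; the excess of 14 suppresses self-condensation of 13. Attack anti to the 3-benzyloxy group of unit M sets its C4 as 4β.

Step 13
Reactants: 15 trimer triacetate
Product: 16 [penta-O-benzyl-epicatechin]-(4β→6)-[3,5,7,4′-tetra-O-benzyl-epiafzelechin]-(4β→8)-[penta-O-benzyl-epicatechin]-(4β→2)-phloroglucinol
Conditions: K2CO3 (0.3 equiv), MeOH–THF, 0 °C, argon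
Reagents that add atoms: none
Why: Base-catalysed methanolysis of the three aryl acetates; benzyl ethers and interflavan bonds are stable to mild base, and oxygen is excluded because of the free phloroglucinol ring.

Step 14
Reactants: 17 3,4-bis(benzyloxy)benzaldehyde
Product: 18 rac-1-[3,4-bis(benzyloxy)phenyl]prop-2-en-1-ol
Conditions: CH2=CHMgBr, THF, 0 °C; aq NH4Cl
Reagents that add atoms: vinylmagnesium bromide, C=C[Mg]Br
Why: Grignard 1,2-addition, as in step 5.

Step 15
Reactants: 18 rac-1-[3,4-bis(benzyloxy)phenyl]prop-2-en-1-ol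
Product: 19 (S)-[3,4-bis(benzyloxy)phenyl][(2R)-oxiran-2-yl]methanol
Conditions: Ti(OiPr)4 (15 mol %), L-(+)-diisopropyl tartrate (18 mol %), t-BuOOH (0.6 equiv), 4 Å molecular sieves, CH2Cl2, −20 °C
Reagents that add atoms: tert-butyl hydroperoxide, CC(C)(C)OO
Why: Sharpless kinetic resolution as in step 6; the oxirane carbon (R) becomes C3 of unit B and the (S)-carbinol carbon is inverted in step 16.

Step 16
Reactants: 16 trimer triol; 19 (S)-[3,4-bis(benzyloxy)phenyl][(2R)-oxiran-2-yl]methanol
Product: 20 5-O-{(R)-[3,4-bis(benzyloxy)phenyl][(2R)-oxiran-2-yl]methyl} ether of 16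
Conditions: PPh3, DIAD, toluene–THF, 0 °C
Reagents that add atoms: none
Why: Mitsunobu etherification with inversion (S to R), which sets C2 of unit B. The hydroxyl para to the flavanyl group is the only one not flanked by the trimer, and 16 contains no other free hydroxyl.

Step 17
Reactants: 20 5-O-{(R)-[3,4-bis(benzyloxy)phenyl][(2R)-oxiran-2-yl]methyl} ether of 16
Product: 21 [penta-O-benzyl-epicatechin]-(4β→6)-[3,5,7,4′-tetra-O-benzyl-epiafzelechin]-(4β→8)-[penta-O-benzyl-epicatechin]-(4β→6)-3′,4′-di-O-benzyl-(−)-epicatechin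
Conditions: BF3·OEt2 (20 mol %), CH2Cl2, −78 to −30 °C
Reagents that add atoms: none
Why: The same 6-endo epoxy-arene Friedel–Crafts cyclization as in step 8 closes ring C of unit B; the two ortho carbons are equivalent, so the unit U–unit B bond becomes 4→6. C2 and C3 of unit B (2R,3R, cis) are carried over unchanged from 20.

Step 18
Reactants: 21 partially benzylated tetramer
Product: 22 epicatechin-(4β→6)-epiafzelechin-(4β→8)-epicatechin-(4β→6)-epicatechin (CNP0103636.1)
Conditions: H2 (1 atm), Pd(OH)2/C, THF–MeOH–H2O, rt; filtration under argon, lyophilization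
Reagents that add atoms: none
Why: Hydrogenolysis of the sixteen benzyl ethers under neutral conditions; no stereocentre is touched, and the acid-labile interflavan bonds are not exposed to acid.

Compound list

1 | (−)-epicatechin, (2R,3R)-2-(3,4-dihydroxyphenyl)chromane-3,5,7-triol | O[C@@H]1Cc2c(O)cc(O)cc2O[C@@H]1c1ccc(O)c(O)c1 | starting material
2 | 5,7,3′,4′-tetra-O-benzyl-(−)-epicatechin (2R,3R; 3-OH free) | [C@H]1(c8ccc(OCc9ccccc9)c(OCc9ccccc9)c8)Oc2cc(OCc9ccccc9)cc(OCc9ccccc9)c2C[C@H]1O | intermediate
3 | 3,5,7,3′,4′-penta-O-benzyl-(−)-epicatechin (2R,3R) | [C@H]1(c8ccc(OCc9ccccc9)c(OCc9ccccc9)c8)Oc2cc(OCc9ccccc9)cc(OCc9ccccc9)c2C[C@H]1OCc9ccccc9 | intermediate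
4 | 3,5,7,3′,4′-penta-O-benzyl-4β-(2-ethoxyethoxy)-(−)-epicatechin (2R,3R,4S; alkoxy group trans to O3) | [C@H]1(c8ccc(OCc9ccccc9)c(OCc9ccccc9)c8)Oc2cc(OCc9ccccc9)cc(OCc9ccccc9)c2[C@H](OCCOCC)[C@H]1OCc9ccccc9 | intermediate
5 | phloroglucinol (benzene-1,3,5-triol) | Oc1cc(O)cc(O)c1 | starting material
6 | 3,5,7,3′,4′-penta-O-benzyl-epicatechin-(4β→2)-phloroglucinol (2-(flavan-4β-yl)benzene-1,3,5-triol; unit T 2R,3R, aryl group trans to O3) | [C@H]1(c8ccc(OCc9ccccc9)c(OCc9ccccc9)c8)Oc2cc(OCc9ccccc9)cc(OCc9ccccc9)c2[C@H](c3c(O)cc(O)cc3O)[C@H]1OCc9ccccc9 | intermediate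
7 | 4-(benzyloxy)benzaldehyde | O=Cc1ccc(OCc2ccccc2)cc1 | starting material
8 | rac-1-[4-(benzyloxy)phenyl]prop-2-en-1-ol | C=CC(O)c1ccc(OCc2ccccc2)cc1 | intermediate
9 | (S)-[4-(benzyloxy)phenyl][(2R)-oxiran-2-yl]methanol (erythro) | O[C@@H](c1ccc(OCc2ccccc2)cc1)[C@H]1CO1 | intermediate
10 | 5-O-{(R)-[4-(benzyloxy)phenyl][(2R)-oxiran-2-yl]methyl} ether of 6 (ether on the hydroxyl para to the flavanyl group; 1-OH and 3-OH free) | [C@H]1(c8ccc(OCc9ccccc9)c(OCc9ccccc9)c8)Oc2cc(OCc9ccccc9)cc(OCc9ccccc9)c2[C@H](c3c(O)cc(O[C@H](c8ccc(OCc9ccccc9)cc8)[C@H]4CO4)cc3O)[C@H]1OCc9ccccc9 | intermediate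
11 | 3,5,7,3′,4′-penta-O-benzyl-epicatechin-(4β→6)-4′-O-benzyl-(−)-epiafzelechin (unit M 2R,3R; its 3-OH, 5-OH and 7-OH free) | [C@H]1(c8ccc(OCc9ccccc9)c(OCc9ccccc9)c8)Oc2cc(OCc9ccccc9)cc(OCc9ccccc9)c2[C@H](c3c(O)cc4c(c3O)C[C@@H](O)[C@@H](c8ccc(OCc9ccccc9)cc8)O4)[C@H]1OCc9ccccc9 | intermediate
12 | 3,5,7,3′,4′-penta-O-benzyl-epicatechin-(4β→6)-3,5,7,4′-tetra-O-benzyl-epiafzelechin | [C@H]1(c8ccc(OCc9ccccc9)c(OCc9ccccc9)c8)Oc2cc(OCc9ccccc9)cc(OCc9ccccc9)c2[C@H](c3c(OCc9ccccc9)cc4c(c3OCc9ccccc9)C[C@@H](OCc9ccccc9)[C@@H](c8ccc(OCc9ccccc9)cc8)O4)[C@H]1OCc9ccccc9 | intermediate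
13 | derivative of 12 with a 4β-(2-ethoxyethoxy) group on C4 of unit M (trans to its 3-benzyloxy group) | [C@H]1(c8ccc(OCc9ccccc9)c(OCc9ccccc9)c8)Oc2cc(OCc9ccccc9)cc(OCc9ccccc9)c2[C@H](c3c(OCc9ccccc9)cc4c(c3OCc9ccccc9)[C@H](OCCOCC)[C@@H](OCc9ccccc9)[C@@H](c8ccc(OCc9ccccc9)cc8)O4)[C@H]1OCc9ccccc9 | intermediate
14 | tri-O-acetate of 6 (1,3,5-triacetoxy-2-(flavan-4β-yl)benzene) | [C@H]1(c8ccc(OCc9ccccc9)c(OCc9ccccc9)c8)Oc2cc(OCc9ccccc9)cc(OCc9ccccc9)c2[C@H](c3c(OC(C)=O)cc(OC(C)=O)cc3OC(C)=O)[C@H]1OCc9ccccc9 | intermediate
15 | [penta-O-benzyl-epicatechin]-(4β→6)-[3,5,7,4′-tetra-O-benzyl-epiafzelechin]-(4β→8)-[penta-O-benzyl-epicatechin]-(4β→2)-phloroglucinol triacetate | [C@H]1(c8ccc(OCc9ccccc9)c(OCc9ccccc9)c8)Oc2cc(OCc9ccccc9)cc(OCc9ccccc9)c2[C@H](c3c(OCc9ccccc9)cc4c(c3OCc9ccccc9)[C@H](c5c(OCc9ccccc9)cc(OCc9ccccc9)c6c5O[C@H](c8ccc(OCc9ccccc9)c(OCc9ccccc9)c8)[C@H](OCc9ccccc9)[C@H]6c7c(OC(C)=O)cc(OC(C)=O)cc7OC(C)=O)[C@@H](OCc9ccccc9)[C@@H](c8ccc(OCc9ccccc9)cc8)O4)[C@H]1OCc9ccccc9 | intermediate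
16 | triol corresponding to 15 (free benzene-1,3,5-triol ring on C4β of unit U) | [C@H]1(c8ccc(OCc9ccccc9)c(OCc9ccccc9)c8)Oc2cc(OCc9ccccc9)cc(OCc9ccccc9)c2[C@H](c3c(OCc9ccccc9)cc4c(c3OCc9ccccc9)[C@H](c5c(OCc9ccccc9)cc(OCc9ccccc9)c6c5O[C@H](c8ccc(OCc9ccccc9)c(OCc9ccccc9)c8)[C@H](OCc9ccccc9)[C@H]6c7c(O)cc(O)cc7O)[C@@H](OCc9ccccc9)[C@@H](c8ccc(OCc9ccccc9)cc8)O4)[C@H]1OCc9ccccc9 | intermediate
17 | 3,4-bis(benzyloxy)benzaldehyde | O=Cc1ccc(OCc2ccccc2)c(OCc2ccccc2)c1 | starting material
18 | rac-1-[3,4-bis(benzyloxy)phenyl]prop-2-en-1-ol | C=CC(O)c1ccc(OCc2ccccc2)c(OCc2ccccc2)c1 | intermediate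
19 | (S)-[3,4-bis(benzyloxy)phenyl][(2R)-oxiran-2-yl]methanol (erythro) | O[C@@H](c1ccc(OCc2ccccc2)c(OCc2ccccc2)c1)[C@H]1CO1 | intermediate
20 | 5-O-{(R)-[3,4-bis(benzyloxy)phenyl][(2R)-oxiran-2-yl]methyl} ether of 16 (ether on the hydroxyl para to the flavanyl group) | [C@H]1(c8ccc(OCc9ccccc9)c(OCc9ccccc9)c8)Oc2cc(OCc9ccccc9)cc(OCc9ccccc9)c2[C@H](c3c(OCc9ccccc9)cc4c(c3OCc9ccccc9)[C@H](c5c(OCc9ccccc9)cc(OCc9ccccc9)c6c5O[C@H](c8ccc(OCc9ccccc9)c(OCc9ccccc9)c8)[C@H](OCc9ccccc9)[C@H]6c7c(O)cc(O[C@H](c8ccc(OCc9ccccc9)c(OCc9ccccc9)c8)[C@H]2CO2)cc7O)[C@@H](OCc9ccccc9)[C@@H](c8ccc(OCc9ccccc9)cc8)O4)[C@H]1OCc9ccccc9 | intermediate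
21 | [penta-O-benzyl-epicatechin]-(4β→6)-[3,5,7,4′-tetra-O-benzyl-epiafzelechin]-(4β→8)-[penta-O-benzyl-epicatechin]-(4β→6)-3′,4′-di-O-benzyl-(−)-epicatechin (unit B 2R,3R; its 3-OH, 5-OH and 7-OH free) | [C@H]1(c8ccc(OCc9ccccc9)c(OCc9ccccc9)c8)Oc2cc(OCc9ccccc9)cc(OCc9ccccc9)c2[C@H](c3c(OCc9ccccc9)cc4c(c3OCc9ccccc9)[C@H](c5c(OCc9ccccc9)cc(OCc9ccccc9)c6c5O[C@H](c8ccc(OCc9ccccc9)c(OCc9ccccc9)c8)[C@H](OCc9ccccc9)[C@H]6c7c(O)cc2c(c7O)C[C@@H](O)[C@@H](c8ccc(OCc9ccccc9)c(OCc9ccccc9)c8)O2)[C@@H](OCc9ccccc9)[C@@H](c8ccc(OCc9ccccc9)cc8)O4)[C@H]1OCc9ccccc9 | intermediate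
22 | epicatechin-(4β→6)-epiafzelechin-(4β→8)-epicatechin-(4β→6)-epicatechin (CNP0103636.1; all units 2R,3R, all interflavan bonds trans to O3) | Oc1ccc([C@H]2Oc3cc(O)c([C@H]4c5c(O)cc(O)cc5O[C@H](c5ccc(O)c(O)c5)[C@@H]4O)c(O)c3[C@H](c3c(O)cc(O)c4c3O[C@H](c3ccc(O)c(O)c3)[C@H](O)[C@H]4c3c(O)cc4c(c3O)C[C@@H](O)[C@@H](c3ccc(O)c(O)c3)O4)[C@H]2O)cc1 | target

Total step count: 18. Longest linear sequence: 13 steps from 1 (steps 1, 2, 3, 4, 7, 8, 9, 10, 12, 13, 16, 17, 18).

Steps least certain to work

Step 8 (key step; step 17 is its twin). The most likely failure is that the Lewis acid ionizes the substrate elsewhere before the ring closes. Ionization can occur at the internal epoxide carbon, with a 1,2-shift of the neighbouring aryl group or of hydride, or at the p-benzyloxybenzylic C2–O1 ether, with epimerization or cleavage at C2; both positions can carry positive charge and compete with the SN2-like attack at the terminal carbon. The fallback leaves the cationic manifold altogether. It sets out from 10 and returns to the route at 11. The two free phenols of 10 are converted into lithium phenoxides (LiOtBu, 2.2 equiv, toluene, 60 °C), and the carbon ortho and para to the phenoxide oxygens alkylates itself with the terminal epoxide carbon. Such phenoxide C-alkylation in a non-polar solvent makes the same C4–C4a bond without any acid; no new compound is formed on the way. The same change applies to 20 and 21.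

Step 7 (step 16 is its twin). Two processes may intrude. One is etherification of a hydroxyl ortho to the flavanyl group, which after ring closure would deliver the 4→8 isomer; the preference for the para hydroxyl rests on steric shielding only. The other is partial loss of inversion through ionization of the p-benzyloxybenzylic oxyphosphonium ion. The fallback replaces direct selective etherification by differentiation with protecting groups. It sets out from 6 and comes back at 12. Pivaloyl chloride in pyridine at −20 °C acylates the unhindered para hydroxyl to give the 5-O-pivalate F1; any mis-acylated material is removed at this cheap stage. Benzylation (BnBr, K2CO3, acetone) gives the 1,3-di-O-benzyl 5-O-pivalate F2, and NaOMe in MeOH frees the single phenol of the 1,3-di-O-benzyl ether F3. The Mitsunobu reaction of F3 with 9 can then occur at one oxygen only and gives the epoxy ether F4. Cyclization under the conditions of step 8 gives the dimer F5, which has a free 3-OH on unit M. Benzylation of F5 (NaH, BnBr) gives 12.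

Step 10. Hydride abstraction by DDQ may not be confined to the CH2 C4 of unit M. The tertiary, doubly benzylic C4–H of unit T or the benzylic ether methylenes could also be attacked, because the dimer offers several electron-rich benzylic positions. The fallback installs the C4 leaving group during ring construction instead of by C–H oxidation. It sets out from 10 and comes back at 15. Thiophenol with Et3N opens the terminal epoxide carbon of 10 to the β-hydroxy sulfide F6. NaH and BnBr cap its three hydroxyls to give the tri-O-benzyl sulfide F7, and m-CPBA (1.0 equiv, CH2Cl2, −78 °C) gives the sulfoxide F8. Trifluoroacetic anhydride then triggers a Pummerer reaction, and the thionium ion at C4 is captured by the ortho carbon of the phloroglucinol ether (again either of two equivalent carbons), which gives the 4-(phenylthio) dimer F9 as a mixture of C4 epimers. Thiophilic activation of F9 with AgBF4 in THF in the presence of 14 forms the C4(M)–C8(U) bond and gives 15.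

Step 6 (step 15 is its twin). The resolution may discriminate the enantiomers incompletely, and the p-benzyloxybenzylic epoxy alcohol may be opened by isopropoxide on titanium during the long reaction time; the yield is in any case capped at one half. The fallback sets the carbinol centre by enantioselective C–C bond formation instead of by resolution. It sets out from 7 and comes back at 9. Addition of (CH2=CH)2Zn to 7 in the presence of a chiral amino-alcohol ligand of the appropriate handedness gives (R)-1-[4-(benzyloxy)phenyl]prop-2-en-1-ol F10. The matched Ti(OiPr)4/L-(+)-diisopropyl tartrate/t-BuOOH epoxidation of F10 can then be run quickly to full conversion and gives 9.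

Further compounds

F0 | step 8 | none | none
F1 | step 7 | 5-O-pivalate of 6 (pivalate on the hydroxyl para to the flavanyl group) | [C@H]1(c8ccc(OCc9ccccc9)c(OCc9ccccc9)c8)Oc2cc(OCc9ccccc9)cc(OCc9ccccc9)c2[C@H](c3c(O)cc(OC(=O)C(C)(C)C)cc3O)[C@H]1OCc9ccccc9
F2 | step 7 | 1,3-di-O-benzyl 5-O-pivalate of 6 | [C@H]1(c8ccc(OCc9ccccc9)c(OCc9ccccc9)c8)Oc2cc(OCc9ccccc9)cc(OCc9ccccc9)c2[C@H](c3c(OCc9ccccc9)cc(OC(=O)C(C)(C)C)cc3OCc9ccccc9)[C@H]1OCc9ccccc9
F3 | step 7 | 1,3-di-O-benzyl ether of 6 (5-OH free) | [C@H]1(c8ccc(OCc9ccccc9)c(OCc9ccccc9)c8)Oc2cc(OCc9ccccc9)cc(OCc9ccccc9)c2[C@H](c3c(OCc9ccccc9)cc(O)cc3OCc9ccccc9)[C@H]1OCc9ccccc9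
F4 | step 7 | 5-O-{(R)-[4-(benzyloxy)phenyl][(2R)-oxiran-2-yl]methyl} ether of F3 | [C@H]1(c8ccc(OCc9ccccc9)c(OCc9ccccc9)c8)Oc2cc(OCc9ccccc9)cc(OCc9ccccc9)c2[C@H](c3c(OCc9ccccc9)cc(O[C@H](c8ccc(OCc9ccccc9)cc8)[C@H]4CO4)cc3OCc9ccccc9)[C@H]1OCc9ccccc9
F5 | step 7 | 3,5,7,3′,4′-penta-O-benzyl-epicatechin-(4β→6)-5,7,4′-tri-O-benzyl-(−)-epiafzelechin (3-OH of unit M free) | [C@H]1(c8ccc(OCc9ccccc9)c(OCc9ccccc9)c8)Oc2cc(OCc9ccccc9)cc(OCc9ccccc9)c2[C@H](c3c(OCc9ccccc9)cc4c(c3OCc9ccccc9)C[C@@H](O)[C@@H](c8ccc(OCc9ccccc9)cc8)O4)[C@H]1OCc9ccccc9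
F6 | step 10 | β-hydroxy sulfide from 10 (epoxide opened by thiophenol at the terminal carbon; configuration of both chain carbons as in 10) | [C@H]1(c8ccc(OCc9ccccc9)c(OCc9ccccc9)c8)Oc2cc(OCc9ccccc9)cc(OCc9ccccc9)c2[C@H](c3c(O)cc(O[C@H](c8ccc(OCc9ccccc9)cc8)[C@H](O)CSc9ccccc9)cc3O)[C@H]1OCc9ccccc9
F7 | step 10 | tri-O-benzyl ether of F6 | [C@H]1(c8ccc(OCc9ccccc9)c(OCc9ccccc9)c8)Oc2cc(OCc9ccccc9)cc(OCc9ccccc9)c2[C@H](c3c(OCc9ccccc9)cc(O[C@H](c8ccc(OCc9ccccc9)cc8)[C@H](OCc9ccccc9)CSc9ccccc9)cc3OCc9ccccc9)[C@H]1OCc9ccccc9
F8 | step 10 | sulfoxide of F7 (mixture at sulfur) | [C@H]1(c8ccc(OCc9ccccc9)c(OCc9ccccc9)c8)Oc2cc(OCc9ccccc9)cc(OCc9ccccc9)c2[C@H](c3c(OCc9ccccc9)cc(O[C@H](c8ccc(OCc9ccccc9)cc8)[C@H](OCc9ccccc9)CS(=O)c9ccccc9)cc3OCc9ccccc9)[C@H]1OCc9ccccc9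
F9 | step 10 | 4-(phenylthio) derivative of 12 on C4 of unit M (mixture of C4 epimers) | [C@H]1(c8ccc(OCc9ccccc9)c(OCc9ccccc9)c8)Oc2cc(OCc9ccccc9)cc(OCc9ccccc9)c2[C@H](c3c(OCc9ccccc9)cc4c(c3OCc9ccccc9)C(Sc9ccccc9)[C@@H](OCc9ccccc9)[C@@H](c8ccc(OCc9ccccc9)cc8)O4)[C@H]1OCc9ccccc9
F10 | step 6 | (R)-1-[4-(benzyloxy)phenyl]prop-2-en-1-ol | C=C[C@@H](O)c1ccc(OCc2ccccc2)cc1
A1 | alternative 1 | 8-bromo-5,7,3′,4′-tetra-O-benzyl-(−)-epicatechin (2R,3R) | [C@H]1(c8ccc(OCc9ccccc9)c(OCc9ccccc9)c8)Oc2c(Br)c(OCc9ccccc9)cc(OCc9ccccc9)c2C[C@H]1O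
A2 | alternative 1 | 8-bromo-5,7,4′-tri-O-benzyl-(−)-epiafzelechin (2R,3R) | [C@H]1(c8ccc(OCc9ccccc9)cc8)Oc2c(Br)c(OCc9ccccc9)cc(OCc9ccccc9)c2C[C@H]1O
A3 | alternative 2 | 4-oxo derivative of 5,7,3′,4′-tetra-O-benzyl-3-O-(tert-butyldimethylsilyl)-(−)-epicatechin (2R; aryl and silyloxy groups cis) | [C@H]1(c8ccc(OCc9ccccc9)c(OCc9ccccc9)c8)Oc2cc(OCc9ccccc9)cc(OCc9ccccc9)c2C(=O)[C@H]1O[Si](C)(C)C(C)(C)C
A4 | alternative 2 | 6-bromo-5,7,3′,4′-tetra-O-benzyl-3-O-(tert-butyldimethylsilyl)-(−)-epicatechin (2R,3R) | [C@H]1(c8ccc(OCc9ccccc9)c(OCc9ccccc9)c8)Oc2cc(OCc9ccccc9)c(Br)c(OCc9ccccc9)c2C[C@H]1O[Si](C)(C)C(C)(C)C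
A5 | alternative 3 | (1S,2R)-1-[4-(benzyloxy)phenyl]-3-(2,4,6-trihydroxyphenyl)propane-1,2-diol | O[C@@H](c1ccc(OCc2ccccc2)cc1)[C@H](O)Cc1c(O)cc(O)cc1O
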